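**Reading the peak.** At each time of reading, the earlier maple run gives target and substrate as fractions of its charge. Target is highest at 4.00 h, with a reading of 21.8%.

- maple: substrate 0.050 M; gas phase 31 mM (held); run made earlier
- flask: substrate 0.10 M; gas phase 31 mM (held); time 30 h

maple run (percent of the substrate charged)

| time / h | target / % | substrate / % |
|---|---|---|
| 0.833 | 10.8 | 87.0 |
| 2.50 | 20.7 | 62.5 |
| 4.00 | 21.8 | 46.8 |
| 6.00 | 18.3 | 31.6 |
| 10.0 | 10.2 | 15.4 |

(scatter of a reading: 0.5 percentage points)

- at the start none of the gas phase is in solution

* time, not beyond 30 h, at which the flask holds most target
* the amount of target, in percent of the substrate charged, at that time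
* earliest time at which at least nineteen twentieths of that best amount are there
* latest time at which they still are

**Bench rule.** Substrate falls steadily, like a pseudo-first-order decay. My rule of thumb follows from that: with such a fall, the curve in fractions of the charge does not depend on the charge. The flask should then copy maple, with its peak near 21.8% at 4.00 h.

**Counting turnovers.** To find where the rule stops, I compare the gas with the charge. Saturated solution holds dissolved gas equal to 31.0% of the charge in the flask and 62.0% in maple. So I count turnovers, 3.23: how many times the dissolved gas at saturation must be replaced for each substrate to receive one gas. Maple needs 1.61, so the flask needs twice as many.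

If target also reacts with substrate, that step gains on the step of target with dissolved gas in proportion to this count. I therefore keep the maple time and commit to a peak below the maple reading.

**The result.** The forecast, reasoning that “the flask draws gas twice as fast”, gives 21.4% at 3.9 h, with a window from 2.7 h to 5.3 h.

The flask peaks at 3.35 h with 20.0%, and holds the asked share of that from 2.36 h to 4.62 h. My maple time is later than this, but the lower peak stands: raising the charge from maple's takes the best from 21.9% to 20.0%. After 300 h the flask holds 79.7% over-reacted product and 20.3% side product. Side product counts as two, so that is 7.83 over-reacted per side product, and multiplying by the turnovers gives 25.3.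

    substrate + target → side product (k = 4.20 × 10⁻⁴ M⁻¹ s⁻¹)
    substrate + dissolved gas ⇌ target (K = 1100 M⁻¹, k = 0.00170 M⁻¹ s⁻¹)
    dissolved gas + target → over-reacted product (k = 0.00360 M⁻¹ s⁻¹)
    gas phase ⇌ dissolved gas, rate k4*(csat - [dissolved gas]) (kL = 0.00350 s⁻¹)

**Second flask.** With 0.25 M of substrate the count is 8.06, so I expect 3.13 over-reacted per side product, which puts 39.0% of the charge in side product. The computed flask ends with 38.8% there, and its best target is 15.9%.

All runs are calculated on assumed constants.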